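**Retrosynthetic overview**
- The target is reached from its 7,7''-di-O-benzyl ether by hydrogenolysis; the two C4/C4'' ketones come from the C4/C4'' methylenes of a 3,3''-biflavan by benzylic oxidation.
- Feature: in each pyran ring (O1–C2–C3–C4–C4a–C8a) the bonds O1–C2 and C3–C4 are cut. O1, C8a, C4a and C4 then belong to an A-ring ortho-quinone methide, and C2=C3 and C2''=C3'', already joined through C3–C3'', are the two E double bonds of 1,4-bis(4-methoxyphenyl)buta-1,3-diene.
- Ring order: the pyran ring of the first flavan unit, then that of the second, in one flask by two hetero-Diels–Alder additions under one chiral phosphoric acid; no other ring is formed.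
- The diene comes from 4-methoxycinnamaldehyde and a 4-methoxybenzyl phosphonate by olefination; the quinone methide precursor (a salicyl alcohol) comes from 2,4,6-trihydroxybenzaldehyde by benzylation, mono-methylation and reduction.

Key step: step 5

Remark on the chemistry: the enantiomer of the phosphoric acid is chosen to give the (2S,3R) sense in each cycloaddition; the sense is checked by a trial mono-addition.

**Route**

Step 1
Reactants: 1 (E)-4-methoxycinnamaldehyde; 2 diethyl (4-methoxybenzyl)phosphonate
Product: 3 (1E,3E)-1,4-bis(4-methoxyphenyl)buta-1,3-diene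
Conditions: NaH, THF, 0 °C → rt
Reagents that add atoms: none
Why: Horner–Wadsworth–Emmons olefination of the enal with the semi-stabilised benzylic phosphonate anion, which leaves the existing E-alkene untouched and should form the new one E through the thermodynamically controlled elimination of the oxaphosphetane.

Step 2
Reactants: 4 2,4,6-trihydroxybenzaldehyde; 5 benzyl bromide (1.0 equiv)
Product: 6 4-(benzyloxy)-2,6-dihydroxybenzaldehyde
Conditions: KHCO3, DMF, rt
Reagents that add atoms: none
Why: Williamson etherification in which the 4-OH, the most acidic phenol (para to the formyl group and not chelated to it), should be the only one alkylated by one equivalent of bromide with a hydrogen carbonate base.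

Step 3
Reactants: 6 4-(benzyloxy)-2,6-dihydroxybenzaldehyde
Product: 7 4-(benzyloxy)-2-hydroxy-6-methoxybenzaldehyde
Conditions: MeI (1.05 equiv), K2CO3, acetone, rt
Reagents that add atoms: iodomethane, CI
Why: Williamson methylation of one of the two equivalent ortho-phenols, expected to stop at the mono-ether because the remaining phenol is then held in a strong hydrogen bond to the formyl oxygen and is a poor nucleophile.

Step 4
Reactants: 7 4-(benzyloxy)-2-hydroxy-6-methoxybenzaldehyde
Product: 8 5-(benzyloxy)-2-(hydroxymethyl)-3-methoxyphenol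
Conditions: NaBH4, THF/EtOH, 0 °C; aq NH4Cl work-up; used at once without chromatography
Reagents that add atoms: none
Why: Borohydride reduction of the aryl aldehyde to the benzylic alcohol, where low temperature, a short reaction time and a near-neutral work-up should keep the electron-rich salicyl alcohol from losing water before the next step.

Step 5
Reactants: 3 (1E,3E)-1,4-bis(4-methoxyphenyl)buta-1,3-diene; 8 5-(benzyloxy)-2-(hydroxymethyl)-3-methoxyphenol (two molecules per molecule of 3)
Product: 11 (2S,3R,2''S,3''R)-7,7''-bis(benzyloxy)-4',4''',5,5''-tetramethoxy-3,3''-biflavan, via ortho-quinone methide 9 (not isolated), via mono-adduct 10 (not isolated)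
Conditions: TRIP [3,3'-bis(2,4,6-triisopropylphenyl)-BINOL hydrogen phosphate] (10 mol %, the enantiomer that delivers the (2S,3R) sense), 4 Å MS, CH2Cl2, 0 °C → rt, 8 (2.4 equiv) added slowly
Reagents that add atoms: none
Why: Proposed new method: the phosphoric acid dehydrates 8 to the hydrogen-bonded ortho-quinone methide 9, whose methylene carbon bonds to an inner carbon of diene 3 while its oxygen bonds to the neighbouring anisyl-bearing carbon in an asynchronous inverse-electron-demand oxa-[4+2] (hetero-Diels–Alder) cycloaddition, and a second molecule of 9 adds in the same way to the isolated anethole-type alkene of mono-adduct 10; the closest known reaction type is the chiral phosphoric acid-catalysed [4+2] cycloaddition of in situ ortho-quinone methides with β-substituted electron-rich styrenes to trans-2-aryl-3-substituted chromans, and its two-fold use on a conjugated 1,4-diarylbutadiene is the untested part. Each of the two pyran rings closes by this intermolecular [4+2] mode, with C4–C3 bond formation leading and O1–C2 bond formation following on the same alkene face. C2/C3 and C2''/C3'' should come out trans because the addition is suprafacial on an E-alkene, and their absolute sense (2S,3R in both halves) is set by the chiral phosphate, which binds 9 through its carbonyl oxygen and exposes one alkene face. The step needs (i) oxygen-to-benzylic regiochemistry in the first addition, which the 4-methoxy groups should favour because each raises the nucleophilicity of the diene carbon β to its own ring and stabilises a benzylic cation more than the extended allyl cation of the competing pathway, (ii) the same facial sense in both additions, which catalyst control should secure because the allylic C3 centre of 10 carries two ring branches of similar size and so biases the styrene faces only weakly, giving the C2-symmetric and not the meso bis-adduct, and (iii) cycloaddition faster than Friedel–Crafts attack of the electron-rich A-rings on 9, which slow addition of 8 is meant to secure.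

Step 6
Reactants: 11 (2S,3R,2''S,3''R)-7,7''-bis(benzyloxy)-4',4''',5,5''-tetramethoxy-3,3''-biflavan
Product: 12 7,7''-bis(benzyloxy)-4',4''',5,5''-tetramethoxy-3,3''-biflavan-4,4''-diol (C2/C3 and C2''/C3'' as in 11; C4/C4'' epimers not separated)
Conditions: DDQ (2.6 equiv), CH2Cl2/H2O (18:1), 0 °C → rt
Reagents that add atoms: water, O
Why: Benzylic C–H oxidation by hydride abstraction with DDQ, the known C4 functionalisation of 5,7-dialkoxyflavans, in which the 5-methoxy, 7-benzyloxy and ring oxygens stabilise the C4 cation far better than C2 is activated, water traps each cation, and aryl benzyl and methyl ethers are inert to the quinone.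

Step 7
Reactants: 12 7,7''-bis(benzyloxy)-4',4''',5,5''-tetramethoxy-3,3''-biflavan-4,4''-diol
Product: 13 (2S,3R,2''S,3''R)-7,7''-bis(benzyloxy)-4',4''',5,5''-tetramethoxy-3,3''-biflavanone (7,7''-di-O-benzyl ether of the target)
Conditions: Dess–Martin periodinane, pyridine, CH2Cl2, 0 °C → rt
Reagents that add atoms: none
Why: Dess–Martin oxidation of the two secondary benzylic alcohols to aryl ketones under buffered conditions, in which all C4 epimers converge and the 2,3-trans arrangement at the now enolisable C3 is the thermodynamically preferred one.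

Step 8
Reactants: 13 (2S,3R,2''S,3''R)-7,7''-bis(benzyloxy)-4',4''',5,5''-tetramethoxy-3,3''-biflavanone
Product: 14 4',4''',5,5''-tetramethylchamaejasmin, (2S,3R,2''S,3''R)
Conditions: H2 (1 atm), 10% Pd/C, EtOAc/THF, rt
Reagents that add atoms: none
Why: Catalytic hydrogenolysis of the two aryl benzyl ethers over palladium, under which the flavanone carbonyls and ring C2–O bonds should survive at room temperature and no base is present that could open the flavanone by retro-oxa-Michael reaction.

**Compound list**
1 | (E)-4-methoxycinnamaldehyde | COc1ccc(/C=C/C=O)cc1 | starting material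
2 | diethyl (4-methoxybenzyl)phosphonate | CCOP(=O)(Cc1ccc(OC)cc1)OCC | starting material
3 | (1E,3E)-1,4-bis(4-methoxyphenyl)buta-1,3-diene | COc1ccc(/C=C/C=C/c2ccc(OC)cc2)cc1 | intermediate
4 | 2,4,6-trihydroxybenzaldehyde | O=Cc1c(O)cc(O)cc1O | starting material
5 | benzyl bromide | BrCc1ccccc1 | starting material
6 | 4-(benzyloxy)-2,6-dihydroxybenzaldehyde | O=Cc1c(O)cc(OCc2ccccc2)cc1O | intermediate
7 | 4-(benzyloxy)-2-hydroxy-6-methoxybenzaldehyde | COc1cc(OCc2ccccc2)cc(O)c1C=O | intermediate
8 | 5-(benzyloxy)-2-(hydroxymethyl)-3-methoxyphenol | COc1cc(OCc2ccccc2)cc(O)c1CO | intermediate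
9 | 3-(benzyloxy)-5-methoxy-6-methylidenecyclohexa-2,4-dien-1-one (ortho-quinone methide) | C=C1C(=O)C=C(OCc2ccccc2)C=C1OC | intermediate
10 | (2S,3R)-7-(benzyloxy)-5-methoxy-2-(4-methoxyphenyl)-3-[(E)-2-(4-methoxyphenyl)ethenyl]chromane (2,3-trans mono-adduct) | COc1ccc([C@H]2Oc3cc(OCc4ccccc4)cc(OC)c3C[C@@H]2/C=C/c2ccc(OC)cc2)cc1 | intermediate
11 | (2S,3R,2''S,3''R)-7,7''-bis(benzyloxy)-4',4''',5,5''-tetramethoxy-3,3''-biflavan (trans,trans, C2-symmetric) | COc1ccc([C@H]2Oc3cc(OCc4ccccc4)cc(OC)c3C[C@@H]2[C@H]2Cc3c(OC)cc(OCc4ccccc4)cc3O[C@@H]2c2ccc(OC)cc2)cc1 | intermediate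
12 | 7,7''-bis(benzyloxy)-4',4''',5,5''-tetramethoxy-3,3''-biflavan-4,4''-diol (C2/C3 as in 11; C4/C4'' undefined) | COc1ccc([C@H]2Oc3cc(OCc4ccccc4)cc(OC)c3C(O)[C@@H]2[C@H]2C(O)c3c(OC)cc(OCc4ccccc4)cc3O[C@@H]2c2ccc(OC)cc2)cc1 | intermediate
13 | (2S,3R,2''S,3''R)-7,7''-bis(benzyloxy)-4',4''',5,5''-tetramethoxy-3,3''-biflavanone | COc1ccc([C@H]2Oc3cc(OCc4ccccc4)cc(OC)c3C(=O)[C@@H]2[C@H]2C(=O)c3c(OC)cc(OCc4ccccc4)cc3O[C@@H]2c2ccc(OC)cc2)cc1 | intermediate
14 | 4',4''',5,5''-tetramethylchamaejasmin, (2S,3R,2''S,3''R) | COc1ccc([C@H]2Oc3cc(O)cc(OC)c3C(=O)[C@@H]2[C@H]2C(=O)c3c(OC)cc(O)cc3O[C@@H]2c2ccc(OC)cc2)cc1 | target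

**Step count**
Total step count: 8
Longest linear sequence: 7 steps (4 → 6 → 7 → 8 → 11 → 12 → 13 → 14)

**Steps most likely to fail**

Step 5 (bears the label "Proposed new method:"). Three processes may defeat it:
- bonding of the quinone methide carbon to the anisyl-bearing terminus of the conjugated diene (the allyl-cation pathway), which would lead to 3-aryl-2-styrylchromans;
- a mismatched second addition that lowers the proportion of the C2-symmetric bis-adduct against the meso one;
- consumption of 9 by Friedel–Crafts alkylation of the electron-rich A-rings.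

The fallback uses known chemistry only, with each cycloaddition run on an isolated β-substituted 4-methoxystyrene, the established substrate class. It sets out from 1 and 8. Luche reduction of 1 (NaBH4, CeCl3, MeOH) would give (E)-3-(4-methoxyphenyl)prop-2-en-1-ol F1, and silylation (TBDPSCl, imidazole, DMF) would give its tert-butyldiphenylsilyl ether F2; a silyl ether is chosen because it is a poor leaving group towards the acid catalyst. Cycloaddition of 9, generated from 8 with the same phosphoric acid (enantiomer as required), to F2 should give the trans-(2S,3R)-3-(silyloxymethyl)chroman F3. TBAF would free the primary alcohol F4. Mitsunobu reaction with 1-phenyl-1H-tetrazole-5-thiol (PPh3, DIAD) would give the tetrazolyl sulfide F5, and oxidation (ammonium molybdate, H2O2, EtOH) the tetrazolyl sulfone F6. Julia–Kocienski olefination of F6 with 4-methoxybenzaldehyde (KHMDS, DME, −60 °C → rt) should deliver the E-styrene 10, now as an isolated compound. The sulfonyl carbanion has no β-leaving group, so the chroman ring should not open. A second catalytic cycloaddition of 10 with 8 comes back to the route at 11.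

Step 6. The processes at risk are competing hydride abstraction at C2 (leading towards flavylium species), loss of a proton from the C4 cation to give a flav-3-ene, and incomplete oxidation of the second half. The fallback sets out from 11 and replaces hydride abstraction by benzylic acetoxylation with lead tetraacetate (benzene, rt → 50 °C), the classical C4 acetoxylation of 5,7-dialkoxyflavans. It would give the 4,4''-diacetate F7, whose methanolysis (K2CO3, MeOH, 0 °C) comes back to the route at 12.

Step 4. The processes at risk are over-reduction to the ortho-cresol, through loss of the benzylic oxygen from the phenoxide/borate and hydride capture of the quinone methide, and self-condensation of the salicyl alcohol during work-up. The fallback sets out from 7 and masks the phenol before reduction. Allylation (allyl bromide, K2CO3, DMF) would give 2-(allyloxy)-4-(benzyloxy)-6-methoxybenzaldehyde F8. Borohydride reduction would then give the stable benzylic alcohol [2-(allyloxy)-4-(benzyloxy)-6-methoxyphenyl]methanol F9, which can be stored. Palladium-catalysed deallylation under basic, non-reducing conditions (Pd(PPh3)4, K2CO3, MeOH, rt) just before use comes back to the route at 8.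

**Further compounds**
F1 | step 5 | (E)-3-(4-methoxyphenyl)prop-2-en-1-ol | COc1ccc(/C=C/CO)cc1
F2 | step 5 | (E)-tert-butyl{[3-(4-methoxyphenyl)prop-2-en-1-yl]oxy}diphenylsilane | COc1ccc(/C=C/CO[Si](c2ccccc2)(c2ccccc2)C(C)(C)C)cc1
F3 | step 5 | (2S,3R)-7-(benzyloxy)-3-{[(tert-butyldiphenylsilyl)oxy]methyl}-5-methoxy-2-(4-methoxyphenyl)chromane (2,3-trans) | COc1ccc([C@H]2Oc3cc(OCc4ccccc4)cc(OC)c3C[C@@H]2CO[Si](c2ccccc2)(c2ccccc2)C(C)(C)C)cc1
F4 | step 5 | [(2S,3R)-7-(benzyloxy)-5-methoxy-2-(4-methoxyphenyl)chroman-3-yl]methanol (2,3-trans) | COc1ccc([C@H]2Oc3cc(OCc4ccccc4)cc(OC)c3C[C@@H]2CO)cc1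
F5 | step 5 | 5-({[(2S,3S)-7-(benzyloxy)-5-methoxy-2-(4-methoxyphenyl)chroman-3-yl]methyl}sulfanyl)-1-phenyl-1H-tetrazole (2,3-trans) | COc1ccc([C@H]2Oc3cc(OCc4ccccc4)cc(OC)c3C[C@@H]2CSc2nnnn2-c2ccccc2)cc1
F6 | step 5 | 5-({[(2S,3S)-7-(benzyloxy)-5-methoxy-2-(4-methoxyphenyl)chroman-3-yl]methyl}sulfonyl)-1-phenyl-1H-tetrazole (2,3-trans) | COc1ccc([C@H]2Oc3cc(OCc4ccccc4)cc(OC)c3C[C@@H]2CS(=O)(=O)c2nnnn2-c2ccccc2)cc1
F7 | step 6 | 7,7''-bis(benzyloxy)-4',4''',5,5''-tetramethoxy-3,3''-biflavan-4,4''-diyl diacetate (C2/C3 as in 11; C4/C4'' undefined) | COc1ccc([C@H]2Oc3cc(OCc4ccccc4)cc(OC)c3C(OC(C)=O)[C@@H]2[C@H]2C(OC(C)=O)c3c(OC)cc(OCc4ccccc4)cc3O[C@@H]2c2ccc(OC)cc2)cc1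
F8 | step 4 | 2-(allyloxy)-4-(benzyloxy)-6-methoxybenzaldehyde | C=CCOc1cc(OCc2ccccc2)cc(OC)c1C=O
F9 | step 4 | [2-(allyloxy)-4-(benzyloxy)-6-methoxyphenyl]methanol | C=CCOc1cc(OCc2ccccc2)cc(OC)c1CO
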